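The runs come from a simulation for an exercise, and the scatter is random.

I decide to judge these flasks by one number, which the autumn run gives as 0.504 after 6.00 h: the reach, minus the natural log of the fraction of starting material left. I take its growth rate as proportional to reagent times free catalyst.

| flask | starting material | reagent | free catalyst | temperature | remark | time |
|---|---|---|---|---|---|---|
| autumn | 0.20 M | 1 M | 1 mM | −5 °C | run made earlier |  |
| noon | 0.20 M | 1 M | 1.5 mM | 25 °C | run made earlier |  |
| maple | 0.20 M | 1.00 M | 2.0 mM |  | at 0 °C until 2.0 h, from then on at 50 °C | 6.0 h |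
| oak | 0.20 M | 1.00 M | 2.0 mM | 25 °C |  | 6.0 h |
| cedar | 0.20 M | 1.00 M | 2.0 mM | 50 °C |  | 6.0 h |
| larch | 0.20 M | 1.00 M | 2.0 mM | 0 °C |  | 6.0 h |

| run | time / h | product / % | starting material / % |
|---|---|---|---|
| autumn | 1.00 | 11.5 | 90.5 |
| autumn | 3.00 | 27.2 | 74.8 |
| autumn | 6.00 | 40.8 | 60.4 |
| autumn | 8.00 | 47.0 | 54.2 |
| autumn | 12.0 | 55.3 | 44.6 |
| autumn | 20.0 | 63.8 | 36.0 |
| noon | 0.250 | 16.7 | 84.7 |
| noon | 0.667 | 22.6 | 77.6 |
| noon | 1.33 | 24.4 | 74.3 |
| noon | 2.00 | 25.2 | 75.0 |
| noon | 3.00 | 25.4 | 75.9 |
| noon | 4.00 | 26.5 | 74.5 |
| noon | 5.00 | 25.5 | 77.2 |

(standard deviation of a reading: 1 percentage point)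

1. the flask with the highest amount of product, in percent of the starting material charged ("all alike" if they lie within 1.5 percentage points) (maple / oak / cedar / larch / all alike)
2. final product, as a percentage of the starting material charged, in maple
3. final product, as a percentage of the starting material charged, in oak
4. final product, as a percentage of the starting material charged, in cedar
5. final product, as a percentage of the starting material charged, in larch

Reagent stands at 5.00 equivalents, and full conversion takes 20.0% of its charge, so I treat the reaction as pseudo-first-order in starting material, and free catalyst is the concentration I follow. The noon run reads 25.5% of product at its last reading, against 63.8% at the last reading of the autumn run, and I read the noon stall as catalyst dying.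

I scale the reach with the catalyst charge. For larch I take twice the autumn reach and ignore the difference in temperature, which gives 1.01, so 63.6% product. For oak, noon's reach of 0.294 becomes 0.392, so 32.4% product. Cedar stands at 50 °C against the 25 °C of noon, so I place it below oak, and I rank maple, with 2.0 h cold before the heat, between oak and larch.

The forecast names larch, with 45% in maple, 32.5% in oak, 11% in cedar and 67% in larch, on the ground that “heat favours death”.

The flasks give 41.4% in maple, 31.1% in oak, 7.43% in cedar and 62.2% in larch, so larch holds the most product.

    starting material + reagent + free catalyst → free catalyst + product (k = 170 M⁻² h⁻¹, Ea = 41.0 kJ mol⁻¹)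
    2 free catalyst → spent catalyst B (k = 58.0 M⁻¹ h⁻¹, Ea = 43.0 kJ mol⁻¹)
    free catalyst → spent catalyst A (k = 0.100 h⁻¹, Ea = 96.0 kJ mol⁻¹)
    (constants at 0 °C)

Larch ends with a reach of 0.973 against my 1.01, and it still holds 26.8% of its free catalyst. The neighbour of larch charged with 0.25 M of reagent has 1.25 equiv of reagent and keeps 26.8% of its free catalyst, the same as larch. Scaling the reach with the reagent charge as well gives 0.252, so 22.3% product. That neighbour ends with 78.8% of its starting material and 21.2% of product.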